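- The ratio I watch reads 4.99 at the last maple point. It is the log of the fraction of left-handed substrate remaining over the same log for the right-handed substrate, the selectivity factor. With it, in these flasks, one reading of the left-handed substrate gives an estimate of the fraction of right-handed substrate.

| flask | left-handed substrate | right-handed substrate | partner | protic impurity | catalyst | remark | time |
|---|---|---|---|---|---|---|---|
| cedar | 0.25 M | 0.25 M | 1.7 equiv | 0.25 M | 3.5 mol% | run made earlier |  |
| maple | 0.25 M | 0.25 M | 2.6 equiv | 0.25 M | 3.5 mol% | run made earlier |  |
| flask | 0.25 M | 0.25 M | 1.20 equiv | 0.250 M | 3.5 mol% |  | 2.0 h |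

| run | time / min | left-handed substrate / % | right-handed substrate / % |
|---|---|---|---|
| cedar | 4.00 | 46.7 | 49.3 |
| cedar | 12.0 | 42.4 | 48.2 |
| cedar | 20.0 | 39.1 | 47.6 |
| cedar | 30.0 | 35.7 | 48.1 |
| cedar | 40.0 | 33.5 | 45.7 |
| cedar | 60.0 | 29.5 | 44.3 |
| cedar | 80.0 | 27.5 | 46.3 |
| maple | 6.00 | 42.4 | 48.7 |
| maple | 8.00 | 41.4 | 47.8 |
| maple | 12.0 | 37.3 | 46.4 |
| maple | 20.0 | 34.0 | 46.6 |
| maple | 30.0 | 29.9 | 44.5 |
| maple | 50.0 | 24.8 | 43.7 |
| maple | 80.0 | 20.7 | 41.9 |

(standard deviation of a reading: 0.5 percentage points)

- catalyst is single-handed; left-handed substrate and right-handed substrate are mirror images of each other, charged as a racemate, each of them at the stated concentration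
- on the list of suspects stand: partner + catalyst + left-handed substrate -> catalyst + left-handed product; partner + catalyst + right-handed substrate -> catalyst + right-handed product; catalyst <-> dormant form; partner + protic impurity -> quenched reagent
- an excess is the difference of the two amounts in percent of their sum
- an excess is below zero if the other one leads

1. part of the left-handed substrate and right-handed substrate charged together that has reacted at 2.0 h
2. excess of left-handed product over right-handed product in the product at 2.0 h
3. excess of right-handed substrate over left-handed substrate among what is left of the two at 2.0 h

- First rung: between the first two cedar readings, the half-life of the left-handed substrate reads 57.4 min.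
- Second rung: between the last two cedar readings, that half-life reads 197 min, longer than early. I read this as catalyst passing to the dormant form and partner being used.
- Third rung: that late cedar half-life exceeds the new flask's 2.0 h, so I expect the left-handed substrate in the new flask still to be falling at the end.
- Slowest rung: the right-handed substrate's late half-life in cedar is 16.4 h, by my ratio.
- Maple's log over cedar's at the last reading is 1.48, and their partner ratio is 1.53. So I scale cedar's log by partner and extend it at the late slope.
- By this reckoning I expect 59.4 % of the flask's left-handed substrate and 90.1 % of its right-handed substrate to remain.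
- My figures are therefore c 25.3 %, eP 60.8 % and eS 20.5 %. My scaling uses the partner charges, not the partner used up during the run.
- The forecast differs from mine: c 24.1 %, eP 61 %, eS 19.4 %. It takes “the rate is first order in partner”.
- The flask gives c 23.0 %, eP 62.8 %, eS 18.8 %.

    partner + catalyst + left-handed substrate → catalyst + left-handed product (k = 0.0840 L² mol⁻² s⁻¹)
    partner + catalyst + right-handed substrate → catalyst + right-handed product (k = 0.0160 L² mol⁻² s⁻¹)
    catalyst ⇌ dormant form (K = 1.90, k = 3.60 × 10⁻⁴ s⁻¹)
    partner + protic impurity → quenched reagent (k = 4.30 × 10⁻⁴ L mol⁻¹ s⁻¹)

- The flask keeps 63 % of its left-handed substrate, which my ratio turns into 91.2 % of the right-handed substrate; the flask shows 91 %. At 2.00 h, the protic impurity uses partner 1.6 times as fast as the left-handed step does, and that step's half-life of left-handed substrate, 8.3 h, is long against the run.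
- With 4.80 equiv of partner, a neighbouring flask keeps 10 % of its left-handed substrate. My ratio gives 63.0 % of the right-handed substrate, and the computed value is 65 %.

(The readings were computed on assumed constants; noise was put on by code.)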